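Everything rests on disconnecting both C–C bonds of the single ketone carbon that bridges C6 of ring A (the benzo ring of the chromene) and the trans CH=CH attached to ring B (the 4-hydroxyphenyl ring). One palladium-catalysed carbonylative Heck reaction inserts CO between a C6 iodide and 4-acetoxystyrene and delivers the complete E-chalcone. The precursor is the (S)-6-iodo-2H-chromene with the free 4-hydroxy-4-methylpentyl chain and both ring-A oxygens masked as methoxymethyl ethers, so that a single mild acid methanolysis finishes the synthesis without an oxidant. C2 is taken from (S)-linalool through an aryl ether formed with the carbinol C–O bond intact; metathesis closes the pyran ring.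

Key step: step 9

Assumption: commercial (S)-(+)-linalool is used at high enantiomeric purity; its carbinol carbon becomes C2 with the same spatial arrangement and the same CIP ranking (O > alkenyl C > CH2 > CH3), so S in linalool corresponds to S in the target; all 2H-chromenes are handled with exclusion of UV light, which could open the pyran ring reversibly and erode C2.

Step 1
Reactants: 1 2-fluorobenzene-1,4-diol
Product: 2 2-fluoro-1,4-bis(methoxymethoxy)benzene
Conditions: MOMCl, i-Pr2NEt, CH2Cl2, 0 °C to rt
Reagents that add atoms: chloromethyl methyl ether, COCCl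
Why: Williamson-type O-alkylation of both phenols by the reactive α-chloro ether gives the bis-acetal; MOM ethers are chosen because they withstand amide bases, alkoxides, ylides, hydride and the Ru and Pd catalysts, acidify the neighbouring ring position for step 3 and come off at the end under mild acid instead of an oxidant.

Step 2
Reactants: 2 2-fluoro-1,4-bis(methoxymethoxy)benzene
Product: 3 1-fluoro-4-iodo-2,5-bis(methoxymethoxy)benzene
Conditions: NIS, CF3CO2H (cat.), MeCN, 0 °C to rt
Reagents that add atoms: N-iodosuccinimide, O=C1CCC(=O)N1I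
Why: Electrophilic aromatic iodination should enter para to fluorine and ortho to an acetal oxygen, the one position where lone-pair donation from both groups stabilises the arenium ion (the site between F and OMOM is crowded, the third is meta to F), and catalytic acid in dry MeCN should leave the acetals intact.

Step 3
Reactants: 3 1-fluoro-4-iodo-2,5-bis(methoxymethoxy)benzene
Product: 6 2-fluoro-5-iodo-3,6-bis(methoxymethoxy)benzaldehyde, via aryllithium 4 (not isolated), via lithium hemiaminal alkoxide 5 (not isolated)
Conditions: LiN(i-Pr)2 (1.1 equiv), THF, −78 °C; DMF, −78 °C; AcOH, −78 °C to rt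
Reagents that add atoms: N,N-dimethylformamide, CN(C)C=O
Why: Directed ortho-metalation: at −78 °C the amide base removes the most acidic ring proton, the one flanked by F and OMOM, without halogen–metal exchange at iodine, and formylation of the aryllithium with DMF fixes CHO, F and I in the 1,2,5-pattern that maps onto C4a, C8a and C6 of the chromene, a pattern that iodination of the preformed aldehyde would not secure.

Step 4
Reactants: 6 2-fluoro-5-iodo-3,6-bis(methoxymethoxy)benzaldehyde; 7 (S)-(+)-linalool
Product: 9 2-{[(3S)-3,7-dimethylocta-1,6-dien-3-yl]oxy}-5-iodo-3,6-bis(methoxymethoxy)benzaldehyde, via potassium linaloolate 8 (not isolated)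
Conditions: 7, KH, THF, 0 °C to rt; then 6, THF–DMF, 0 °C to rt
Reagents that add atoms: none
Why: Nucleophilic aromatic substitution by addition–elimination: the preformed tertiary potassium alkoxide displaces the fluoride activated by the ortho formyl group; the carbinol C–O bond is never broken, so the S configuration of linalool is transferred unchanged to the future C2, and the irreversible deprotonation with KH leaves no base that could attack the aldehyde.

Step 5
Reactants: 9 2-{[(3S)-3,7-dimethylocta-1,6-dien-3-yl]oxy}-5-iodo-3,6-bis(methoxymethoxy)benzaldehyde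
Product: 10 2-{[(3S)-3,7-dimethylocta-1,6-dien-3-yl]oxy}-3-ethenyl-5-iodo-1,4-bis(methoxymethoxy)benzene
Conditions: Ph3PCH3Br, KOt-Bu, THF, 0 °C to rt
Reagents that add atoms: methyltriphenylphosphonium bromide, C[P+](c1ccccc1)(c1ccccc1)c1ccccc1.[Br-]
Why: Wittig methylenation with the unstabilised ylide turns the non-enolisable aldehyde into the styrene needed for ring closure and leaves aryl iodide, acetals and the other alkenes untouched.

Step 6
Reactants: 10 2-{[(3S)-3,7-dimethylocta-1,6-dien-3-yl]oxy}-3-ethenyl-5-iodo-1,4-bis(methoxymethoxy)benzene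
Product: 11 2-{[(3S)-5-(3,3-dimethyloxiran-2-yl)-3-methylpent-1-en-3-yl]oxy}-3-ethenyl-5-iodo-1,4-bis(methoxymethoxy)benzene (both epimers at the oxirane CH)
Conditions: mCPBA (1.05 equiv), CH2Cl2, −20 to 0 °C
Reagents that add atoms: 3-chloroperoxybenzoic acid, OOC(=O)c1cccc(Cl)c1
Why: Prilezhaev epoxidation: the peracid reacts with the electron-rich trisubstituted alkene far faster than with the monosubstituted vinyl and styrenyl groups, which removes the olefin that would compete in the metathesis (cyclopentene formation) and prepares Markovnikov hydration; the oxirane CH forms as both epimers, which does not matter because it becomes CH2 in step 7.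

Step 7
Reactants: 11 2-{[(3S)-5-(3,3-dimethyloxiran-2-yl)-3-methylpent-1-en-3-yl]oxy}-3-ethenyl-5-iodo-1,4-bis(methoxymethoxy)benzene
Product: 12 (6S)-6-[2-ethenyl-4-iodo-3,6-bis(methoxymethoxy)phenoxy]-2,6-dimethyloct-7-en-2-ol
Conditions: LiBHEt3, THF, 0 °C; H2O
Reagents that add atoms: none
Why: Hydride opening of the epoxide by SN2 attack at the less substituted oxirane carbon leaves the oxygen on the tertiary carbon and so completes the 4-hydroxy-4-methylpentyl chain; at 0 °C the trialkylborohydride should open the epoxide much faster than it reduces the aryl iodide.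

Step 8
Reactants: 12 (6S)-6-[2-ethenyl-4-iodo-3,6-bis(methoxymethoxy)phenoxy]-2,6-dimethyloct-7-en-2-ol
Product: 13 5-[(2S)-6-iodo-5,8-bis(methoxymethoxy)-2-methyl-2H-chromen-2-yl]-2-methylpentan-2-ol
Conditions: second-generation Grubbs catalyst (H2IMes)(PCy3)Cl2Ru=CHPh (5 mol%), CH2Cl2, 40 °C, light excluded
Reagents that add atoms: none
Why: Ring-closing olefin metathesis joins the styrenyl and allylic vinyl groups into the six-membered pyran ring with loss of ethylene (the ring allows only the cis alkene); the quaternary centre C2 takes no part, and tertiary alcohol, iodide and acetals are tolerated by the ruthenium carbene.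

Step 9
Reactants: 13 5-[(2S)-6-iodo-5,8-bis(methoxymethoxy)-2-methyl-2H-chromen-2-yl]-2-methylpentan-2-ol; 14 carbon monoxide; 15 4-ethenylphenyl acetate (4-acetoxystyrene)
Product: 16 4-[(1E)-3-[(2S)-2-(4-hydroxy-4-methylpentyl)-5,8-bis(methoxymethoxy)-2-methyl-2H-chromen-6-yl]-3-oxoprop-1-en-1-yl]phenyl acetate
Conditions: Pd(OAc)2 (5 mol%), (1-adamantyl)2P(n-Bu) (10 mol%), Et3N (2 equiv), CO (5 bar), 15 (3 equiv), BHT (cat.), 1,4-dioxane, 90 °C, light excluded
Reagents that add atoms: none
Why: Zerovalent palladium, formed in the flask from Pd(OAc)2 and the bulky electron-rich phosphine, adds oxidatively to the C6–I bond, CO inserts to give an aroylpalladium species, this adds syn across the terminal alkene of 4-acetoxystyrene with the acyl group going to the CH2 carbon, and syn β-hydride elimination releases the E-enone while Et3N takes up HI and returns zerovalent palladium. The closest known reaction type is the palladium-catalysed carbonylative Heck reaction (carbonylative vinylation) of aryl iodides with styrenes, an established entry to chalcones. No ring is closed and no stereocentre is created; the quaternary C2 lies far from the reacting site, and the moderate temperature and exclusion of light should keep the pyran ring from opening electrocyclically. Three selectivities are needed: CO insertion must precede alkene insertion, which the CO pressure, the hindered phosphine and the ortho OMOM group (all slowing direct arylation) should secure; the aroylpalladium must take the unhindered monosubstituted styrene, used in excess, and not the internal cis C3=C4 alkene of the pyran ring; and the E geometry follows from syn insertion and syn elimination through the less crowded conformer. The free tertiary alcohol is too hindered to intercept the acyl complex as an ester, and the aryl acetate and the acetals are inert to the amine base.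

Step 10
Reactants: 16 4-[(1E)-3-[(2S)-2-(4-hydroxy-4-methylpentyl)-5,8-bis(methoxymethoxy)-2-methyl-2H-chromen-6-yl]-3-oxoprop-1-en-1-yl]phenyl acetate
Product: 17 (2E)-1-[(2S)-5,8-dihydroxy-2-(4-hydroxy-4-methylpentyl)-2-methyl-2H-chromen-6-yl]-3-(4-hydroxyphenyl)prop-2-en-1-one
Conditions: HCl (1 M in MeOH), MeOH, 0 °C to rt, Ar, light excluded
Reagents that add atoms: none
Why: Acid-catalysed transacetalisation of both aryl MOM ethers and acid-catalysed transesterification of the aryl acetate with methanol unveil the three phenols in one operation without base or oxidant, so the hydroquinone should not be oxidised nor the 2'-hydroxychalcone isomerised to a flavanone; the C6 acyl group deactivates the chromene alkene towards protonation, the tertiary alcohol should not ionise in dilute methanolic HCl at room temperature, and C2 is untouched.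

Compound list
1 | 2-fluorobenzene-1,4-diol (fluorohydroquinone) | Oc1ccc(O)c(F)c1 | starting material
2 | 2-fluoro-1,4-bis(methoxymethoxy)benzene | COCOc1ccc(OCOC)c(F)c1 | intermediate
3 | 1-fluoro-4-iodo-2,5-bis(methoxymethoxy)benzene | COCOc1cc(F)c(OCOC)cc1I | intermediate
4 | [2-fluoro-5-iodo-3,6-bis(methoxymethoxy)phenyl]lithium | [Li]c1c(F)c(OCOC)cc(I)c1OCOC | intermediate
5 | lithium (dimethylamino)[2-fluoro-5-iodo-3,6-bis(methoxymethoxy)phenyl]methanolate | CN(C)C([O-])c1c(F)c(OCOC)cc(I)c1OCOC.[Li+] | intermediate
6 | 2-fluoro-5-iodo-3,6-bis(methoxymethoxy)benzaldehyde | O=Cc1c(F)c(OCOC)cc(I)c1OCOC | intermediate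
7 | (S)-(+)-linalool, (3S)-3,7-dimethylocta-1,6-dien-3-ol | CC(C)=CCC[C@@](O)(C)C=C | starting material
8 | potassium (3S)-3,7-dimethylocta-1,6-dien-3-olate | CC(C)=CCC[C@@]([O-])(C)C=C.[K+] | intermediate
9 | 2-{[(3S)-3,7-dimethylocta-1,6-dien-3-yl]oxy}-5-iodo-3,6-bis(methoxymethoxy)benzaldehyde | CC(C)=CCC[C@@](Oc1c(C=O)c(OCOC)c(I)cc1OCOC)(C)C=C | intermediate
10 | 2-{[(3S)-3,7-dimethylocta-1,6-dien-3-yl]oxy}-3-ethenyl-5-iodo-1,4-bis(methoxymethoxy)benzene | CC(C)=CCC[C@@](Oc1c(C=C)c(OCOC)c(I)cc1OCOC)(C)C=C | intermediate
11 | 2-{[(3S)-5-(3,3-dimethyloxiran-2-yl)-3-methylpent-1-en-3-yl]oxy}-3-ethenyl-5-iodo-1,4-bis(methoxymethoxy)benzene, both epimers at the oxirane CH | CC1(C)OC1CC[C@@](Oc2c(C=C)c(OCOC)c(I)cc2OCOC)(C)C=C | intermediate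
12 | (6S)-6-[2-ethenyl-4-iodo-3,6-bis(methoxymethoxy)phenoxy]-2,6-dimethyloct-7-en-2-ol | CC(C)(O)CCC[C@@](Oc1c(C=C)c(OCOC)c(I)cc1OCOC)(C)C=C | intermediate
13 | 5-[(2S)-6-iodo-5,8-bis(methoxymethoxy)-2-methyl-2H-chromen-2-yl]-2-methylpentan-2-ol | CC(C)(O)CCC[C@@]1(C)C=Cc2c(OCOC)c(I)cc(OCOC)c2O1 | intermediate
14 | carbon monoxide | [C-]#[O+] | starting material
15 | 4-ethenylphenyl acetate (4-acetoxystyrene) | CC(=O)Oc1ccc(C=C)cc1 | starting material
16 | 4-[(1E)-3-[(2S)-2-(4-hydroxy-4-methylpentyl)-5,8-bis(methoxymethoxy)-2-methyl-2H-chromen-6-yl]-3-oxoprop-1-en-1-yl]phenyl acetate | CC(C)(O)CCC[C@@]1(C)C=Cc2c(OCOC)c(C(=O)/C=C/c3ccc(OC(C)=O)cc3)cc(OCOC)c2O1 | intermediate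
17 | (2E)-1-[(2S)-5,8-dihydroxy-2-(4-hydroxy-4-methylpentyl)-2-methyl-2H-chromen-6-yl]-3-(4-hydroxyphenyl)prop-2-en-1-one | CC(C)(O)CCC[C@@]1(C)C=Cc2c(O)c(C(=O)/C=C/c3ccc(O)cc3)cc(O)c2O1 | target

Total step count: 10
Longest linear sequence: 10 steps (1 to 17); linalool 7 enters at step 4, CO 14 and styrene 15 at step 9.

Steps most likely to fail

For step 9, the danger is that alkene insertion outruns CO insertion (direct Heck arylation), that the styrene polymerises, or that the catalyst is deactivated under CO before the acyl complex meets the alkene. The fallback builds the ketone stepwise by classical chalcone chemistry. It sets out from iodochromene 13: Stille coupling with tributyl(1-ethoxyvinyl)stannane (Pd(PPh3)4, toluene, 100 °C) should give the 6-(1-ethoxyvinyl)chromene F1. Brief treatment with dilute aqueous HCl in THF should hydrolyse the enol ether to the 6-acetylchromene F2. Claisen–Schmidt condensation with commercial 4-(methoxymethoxy)benzaldehyde (KOH, EtOH, rt) should then give the tris-MOM chalcone F3. The acid methanolysis used in step 10 removes all three acetals, and the route is rejoined at target 17.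

For step 4, the danger is slow displacement at the doubly flanked C–F bond, so that reversible addition of the alkoxide to the aldehyde and hydride transfer between the adducts (Cannizzaro–Tishchenko-type disproportionation) take over. The fallback replaces the aldehyde by a nitrile as the activating group. It sets out from aldehyde 6: oxidative amination with I2 in aqueous NH3/THF should give 2-fluoro-5-iodo-3,6-bis(methoxymethoxy)benzonitrile F4, which activates fluoride displacement more strongly and cannot disproportionate. Alkoxide 8 should then give the aryl linalyl ether nitrile F5. Partial reduction with i-Bu2AlH (toluene, −78 °C) and hydrolytic work-up returns the route to aldehyde 9.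

For step 10, the danger is acid-induced addition of methanol to the chromene double bond or its oligomerisation, closure of the liberated 2'-hydroxychalcone to the flavanone, or incomplete ester cleavage. The fallback removes the two kinds of protecting group separately. It sets out from 16: K2CO3 in MeOH at 0 °C, harmless while both ring-A oxygens are still masked, should cleave only the aryl acetate and give the bis-MOM phenol F6. The two acetals are then hydrolysed on NaHSO4 supported on SiO2 in CH2Cl2 at rt, an aprotic heterogeneous medium free of methanol and dissolved mineral acid, to arrive at target 17.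

Further compounds
F1 | step 9 | 5-[(2S)-6-(1-ethoxyethenyl)-5,8-bis(methoxymethoxy)-2-methyl-2H-chromen-2-yl]-2-methylpentan-2-ol | CC(C)(O)CCC[C@@]1(C)C=Cc2c(OCOC)c(C(=C)OCC)cc(OCOC)c2O1
F2 | step 9 | 1-[(2S)-2-(4-hydroxy-4-methylpentyl)-5,8-bis(methoxymethoxy)-2-methyl-2H-chromen-6-yl]ethan-1-one | CC(C)(O)CCC[C@@]1(C)C=Cc2c(OCOC)c(C(C)=O)cc(OCOC)c2O1
F3 | step 9 | (2E)-1-[(2S)-2-(4-hydroxy-4-methylpentyl)-5,8-bis(methoxymethoxy)-2-methyl-2H-chromen-6-yl]-3-[4-(methoxymethoxy)phenyl]prop-2-en-1-one | CC(C)(O)CCC[C@@]1(C)C=Cc2c(OCOC)c(C(=O)/C=C/c3ccc(OCOC)cc3)cc(OCOC)c2O1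
F4 | step 4 | 2-fluoro-5-iodo-3,6-bis(methoxymethoxy)benzonitrile | N#Cc1c(F)c(OCOC)cc(I)c1OCOC
F5 | step 4 | 2-{[(3S)-3,7-dimethylocta-1,6-dien-3-yl]oxy}-5-iodo-3,6-bis(methoxymethoxy)benzonitrile | CC(C)=CCC[C@@](Oc1c(C#N)c(OCOC)c(I)cc1OCOC)(C)C=C
F6 | step 10 | (2E)-3-(4-hydroxyphenyl)-1-[(2S)-2-(4-hydroxy-4-methylpentyl)-5,8-bis(methoxymethoxy)-2-methyl-2H-chromen-6-yl]prop-2-en-1-one | CC(C)(O)CCC[C@@]1(C)C=Cc2c(OCOC)c(C(=O)/C=C/c3ccc(O)cc3)cc(OCOC)c2O1
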